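**Assumptions:** (+)-Secoisolariciresinol (1), the (2S,3S) flaxseed lignan, is commercially available. Pivaloyl chloride acylates its two primary alcohols faster than its two ortho-methoxy-hindered phenols.

**Retrosynthesis**
- (+)-Neoolivil (4) is the all-trans, C2-symmetric 2,5-diaryl-3,4-bis(hydroxymethyl)THF, so the pivalate esters of 3 are removed last.
- The only ring, the THF with both benzylic C–O bonds, is formed in one electrochemical step from dipivalate 2, with the ring oxygen coming from water.
- Both C8 stereocentres come from 1, which is (8S,8'S) and maps directly onto C3/C4 of the target. C7 and C7' are set by reversible benzylic ionisation under these conditions, which funnels to the all-trans ring.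

**Route**

**Step 1**
Reactants: 1 (+)-secoisolariciresinol
Product: 2, 9,9'-di-O-pivaloyl-(+)-secoisolariciresinol
Conditions: PivCl (2.1 equiv), pyridine, CH2Cl2, –20 → 0 °C, 3 h
Reagents that add atoms: pivaloyl chloride, CC(C)(C)C(=O)Cl
Why: Acylation is chemoselective for the unhindered primary alcohols over the hindered guaiacyl phenols. It leaves the phenols free for quinone methide formation and blocks C9/C9'-OH from closing a 7,9'-type ring; no stereocentre is touched.

**Step 2**
Reactants: 2
Product: 3, (+)-neoolivil 9,9'-dipivalate
Conditions: undivided cell, graphite anode, Pt cathode, constant current (~4.2 F/mol), 0.05 M 2 and 0.1 M nBu4NPF6 in HFIP/MeCN/H2O (6:3:1), 0 °C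
Reagents that add atoms: water, O (supplies the ring oxygen)
Why: Proposed new method: anodic oxidation of one free guaiacol gives a p-quinone methide (QM) at C7, which water adds to reversibly, with the 9-pivalate acting as a neighbouring group so that the 7-OH/9-OPiv form is the thermodynamic partner. The C7-hydroxylated ring is slightly harder to oxidise, so the second oxidation occurs on the other ring (CH2). That gives a QM at C7', which is trapped intramolecularly by 7-OH in a 5-exo closure (a 7,7'-epoxy ring). Acidic HFIP keeps the p-oxyaryl benzylic ether C–O bonds reversibly ionisable, so C7/C7' settle to the all-trans arrangement relative to the fixed C8/C8'. The closest known reactions are anodic or DDQ QM-mediated benzylic C–H etherification and the secoisolariciresinol-to-lariciresinol-type cyclisation, but bis-oxygenation with water as the O source has not been shown.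

**Step 3**
Reactants: 3
Product: 4, (+)-neoolivil (plus neopentyl alcohol)
Conditions: LiAlH4 (6 equiv), THF, 0 °C → rt, 2 h; Rochelle-salt work-up
Reagents that add atoms: none
Why: Hydride cleaves both pivalates to the primary alcohols (ester reduction). The 2-aryl-THF benzylic ethers, aryl methyl ethers and stereocentres are unaffected.

**Checks**
- Target: (2R,3S,4S,5R), all-trans; ring size, two CH2OH groups and two guaiacyl groups all match.
- C8/C8' (S,S) come from 1; ring closure gives (R,R) at the aryl-bearing carbons.
- Atom balance: 1 (C20H26O6) → 2 (C30H42O8) → 3 (C30H40O9) by +H2O and –4H → 4 (C20H24O7) after loss of two neopentyl alcohols.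

**Compound list**

| No. | Name | SMILES | Role |
|---|---|---|---|
| 1 | (+)-Secoisolariciresinol, (2S,3S) | OC[C@@H](Cc1ccc(O)c(OC)c1)[C@@H](CO)Cc1ccc(O)c(OC)c1 | starting material |
| 2 | 9,9'-Di-O-pivaloyl-(+)-secoisolariciresinol | CC(C)(C)C(=O)OC[C@@H](Cc1ccc(O)c(OC)c1)[C@@H](COC(=O)C(C)(C)C)Cc1ccc(O)c(OC)c1 | intermediate |
| 3 | (+)-Neoolivil 9,9'-dipivalate | COc1cc([C@@H]2O[C@@H](c3ccc(O)c(OC)c3)[C@H](COC(=O)C(C)(C)C)[C@H]2COC(=O)C(C)(C)C)ccc1O | intermediate |
| 4 | (+)-Neoolivil | COc1cc([C@@H]2O[C@@H](c3ccc(O)c(OC)c3)[C@H](CO)[C@H]2CO)ccc1O | target |

**Total steps:** 3. **Longest linear sequence:** 3.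

**Three steps most likely to fail**
1. **Step 2 (proposed new step).** Possible failures are over-oxidation to the 7-ketone, formation of the 7,9'-epoxy (lariciresinol-type) isomer, and C8 epimerisation through a QM-derived styrene.
   - Fallback (known chemistry, different approach): protect the phenols and pivaloylate the primary OH groups, oxidise both benzylic CH2 groups to the 1,4-diketone (DDQ or Cu/NHPI benzylic oxidation), reduce with NaBH4 to the 7,7'-diol, and cyclodehydrate with TsOH. This is a thermodynamic closure to the all-trans THF, followed by deprotection.
2. **Step 1.** Phenol acylation competes with primary-alcohol acylation.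
   - Fallback: pivaloylate all four OH groups, then cleave only the aryl pivalates selectively (hydrazine acetate or NH4OAc in MeOH/H2O) to reach 2.
3. **Step 3.** Hindered pivalates may cleave incompletely, or the polar free-phenol product may be lost in the aluminium work-up.
   - Fallback: carry 9,9'-diacetate in place of dipivalate (reworking step 1 and the step 2 substrate) and remove it with K2CO3/MeOH.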